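**Retrosynthetic overview**

1. The target comes from acylation of the secondary allylic alcohol of a bicyclic diol-ketone with 4-methoxybenzoyl chloride, itself made from anisole and oxalyl chloride.
2. The β-hydroxy ketone with its α-quaternary methyl comes from a semipinacol 1,2-methyl shift of a ring-fusion 2,3-epoxy tertiary alcohol. This key step sets C8a and the trans ring fusion.
3. The epoxy alcohol comes from hydroxyl-directed epoxidation of a bicyclic dienol, whose seven-membered ring is closed by ring-closing metathesis (second ring formed).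
4. The five-membered ring (first ring formed) comes from a proposed enantioselective nickel-catalysed reductive [3+2] annulation of (E)-5-methylhex-3-en-2-one with an internal alkyne.
5. The alkyne comes from asymmetric alkynylation of acrolein with 2-methylhex-1-en-5-yne, made by Wittig methylenation of hex-5-yn-2-one.

**Assumptions**

- The ligand antipodes named in steps 2 and 4 are taken to give the configurations drawn; if a test run shows the opposite sense, the mirror-image ligand is used.
- L1 = (4R,5R)-1,3-bis(2-isopropylphenyl)-4,5-diphenylimidazolidin-2-ylidene, a C2-symmetric chiral NHC, generated from its tetrafluoroborate salt.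
- Bicyclic compounds carry azulene numbering (C1–C3, C3a, C4–C8, C8a).

**Route**

Step 1
Reactants: 1 hex-5-yn-2-one
Product: 2 2-methylhex-1-en-5-yne
Conditions: Ph3PCH3Br, KOtBu, Et2O, 0 °C to rt; distil
Reagents that add atoms: methyltriphenylphosphonium bromide, C[P+](c1ccccc1)(c1ccccc1)c1ccccc1.[Br-]
Why: Wittig methylenation of the methyl ketone with the non-stabilised ylide; the terminal alkyne C–H is too weakly acidic to quench the ylide and no stereocentre is formed.

Step 2
Reactants: 2 2-methylhex-1-en-5-yne; 3 acrolein (prop-2-enal)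
Product: 4 (3R)-8-methylnona-1,8-dien-4-yn-3-ol
Conditions: (S,S)-ProPhenol (10 mol %), Ph3P=O (20 mol %), Me2Zn (2.5 equiv), 2 (2.5 equiv, excess recovered), toluene, 0–4 °C, slow addition of 3
Reagents that add atoms: none
Why: Catalytic enantioselective zinc alkynylide 1,2-addition to an enal (dinuclear zinc–ProPhenol alkynylation), in which the chiral dizinc pocket binds the aldehyde and delivers the alkynyl group to one carbonyl face to set the (R)-carbinol.

Step 3
Reactants: 4 (3R)-8-methylnona-1,8-dien-4-yn-3-ol
Product: 5 triethyl{[(3R)-8-methylnona-1,8-dien-4-yn-3-yl]oxy}silane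
Conditions: TESCl, imidazole, CH2Cl2, 0 °C
Reagents that add atoms: chlorotriethylsilane, CC[Si](Cl)(CC)CC
Why: Imidazole-promoted silylation masks the secondary hydroxyl so that it can neither direct the later epoxidation nor act as a neighbouring group in the rearrangement; the stereocentre is untouched.

Step 4
Reactants: 5 triethyl{[(3R)-8-methylnona-1,8-dien-4-yn-3-yl]oxy}silane; 6 (E)-5-methylhex-3-en-2-one
Product: 7 (1R,4R)-1-methyl-3-(3-methylbut-3-en-1-yl)-4-(propan-2-yl)-2-[(1R)-1-(triethylsilyloxy)prop-2-en-1-yl]cyclopent-2-en-1-ol (hydroxyl cis to isopropyl)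
Conditions: Ni(cod)2 (10 mol %), L1·HBF4 (12 mol %), KOtBu (12 mol %), Et3B (2 equiv), MeOH (1.5 equiv, slow addition), 6 (1.5 equiv), toluene, 45 °C
Reagents that add atoms: none
Why: Proposed new method: zerovalent nickel bearing the bulky chiral NHC joins the enone β-carbon to the less hindered alkyne carbon by enantio-determining oxidative cyclisation (setting the isopropyl-bearing centre as R), methanol protonates the nickel enolate, and the alkenylnickel then adds 5-exo to the methyl ketone through a four-centred insertion with isopropyl pseudo-equatorial and the ketone methyl on the opposite face (hydroxyl cis to isopropyl) before Et3B returns nickel to the zerovalent state; the closest known reactions are the nickel-catalysed reductive [3+2] annulations of alkynes with enals (giving cyclopentenols) and with aryl enoates (giving cyclopentenones, also enantioselectively with chiral NHCs), whereas simple alkyl enones so far give open-chain reductive coupling in methanol-rich media, so the proton source is held near one equivalent and the electron-rich NHC and Lewis-acidic borane are used to let ketone capture outrun protonolysis of the alkenyl–nickel bond.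

Step 5
Reactants: 7 (1R,4R)-1-methyl-3-(3-methylbut-3-en-1-yl)-4-(propan-2-yl)-2-[(1R)-1-(triethylsilyloxy)prop-2-en-1-yl]cyclopent-2-en-1-ol
Product: 8 (1R,3R,8R)-1,6-dimethyl-3-(propan-2-yl)-8-(triethylsilyloxy)-1,2,3,4,5,8-hexahydroazulen-1-ol
Conditions: second-generation Grubbs catalyst (5 mol %), toluene (5 mM), 70 °C, argon sparge
Reagents that add atoms: none
Why: Ring-closing metathesis between the vinyl group and the 1,1-disubstituted alkene, which sit cis on the cyclopentene double bond, closes the seven-membered ring as a trisubstituted cycloalkene with loss of ethene; the tetrasubstituted ring alkene is inert and no stereocentre changes.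

Step 6
Reactants: 8 (1R,3R,8R)-1,6-dimethyl-3-(propan-2-yl)-8-(triethylsilyloxy)-1,2,3,4,5,8-hexahydroazulen-1-ol
Product: 9 (1R,3R,3aS,8R,8aR)-3a,8a-epoxy-1,6-dimethyl-3-(propan-2-yl)-8-(triethylsilyloxy)-1,2,3,3a,4,5,8,8a-octahydroazulen-1-ol (epoxide oxygen cis to the C1 hydroxyl and the C3 isopropyl)
Conditions: VO(acac)2 (5 mol %), t-BuOOH (1.5 equiv, decane), CH2Cl2, 0 °C
Reagents that add atoms: tert-butyl hydroperoxide, CC(C)(C)OO
Why: Vanadium-catalysed hydroxyl-directed epoxidation, in which the tertiary allylic vanadate delivers the peroxide oxygen to the ring-fusion tetrasubstituted alkene on the face of the hydroxyl, while the remote trisubstituted alkene and the silyl ether neither react nor direct.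

Step 7
Reactants: 9 (1R,3R,3aS,8R,8aR)-3a,8a-epoxy-1,6-dimethyl-3-(propan-2-yl)-8-(triethylsilyloxy)-1,2,3,3a,4,5,8,8a-octahydroazulen-1-ol
Product: 11 (3R,3aS,8R,8aS)-3a,8-dihydroxy-6,8a-dimethyl-3-(propan-2-yl)-3,3a,4,5,8,8a-hexahydroazulen-1(2H)-one, via triethylsilyl ether ketone 10 (not isolated)
Conditions: ZnBr2 (0.5 equiv), CH2Cl2, −20 to 0 °C; then MeCN, 48% aq. HF, 0 °C
Reagents that add atoms: none
Why: Semipinacol rearrangement of a 2,3-epoxy alcohol (1,2-methyl shift), in which zinc chelation of the cis-epoxy alcohol opens the epoxide at C8a while the C1 methyl, the only group antiperiplanar to the breaking C–O bond, migrates to C8a with inversion there, so the new quaternary methyl is trans to the retained C3a oxygen (trans ring fusion) and C1 becomes the ketone; HF then cleaves the Si–O bond without disturbing the aldol unit.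

Step 8
Reactants: 12 anisole
Product: 13 4-methoxybenzoyl chloride
Conditions: (COCl)2 (2 equiv), AlCl3 (1.1 equiv), CH2Cl2, 0 °C, slow addition of 12; distil
Reagents that add atoms: oxalyl chloride, O=C(Cl)C(=O)Cl
Why: Friedel–Crafts chlorocarbonylation, in which the oxalyl chloride–AlCl3 acylium loses CO and attacks para to the methoxy group; adding anisole slowly to excess reagent suppresses diaryl ketone formation.

Step 9
Reactants: 11 (3R,3aS,8R,8aS)-3a,8-dihydroxy-6,8a-dimethyl-3-(propan-2-yl)-3,3a,4,5,8,8a-hexahydroazulen-1(2H)-one; 13 4-methoxybenzoyl chloride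
Product: 14 (3R,3aS,8R,8aS)-3a-hydroxy-6,8a-dimethyl-1-oxo-3-(propan-2-yl)-1,2,3,3a,4,5,8,8a-octahydroazulen-8-yl 4-methoxybenzoate
Conditions: 13 (1.5 equiv), DMAP (0.2 equiv), Et3N (3 equiv), CH2Cl2, 0 °C to rt
Reagents that add atoms: none
Why: DMAP-catalysed acylation (nucleophilic catalysis) esterifies the secondary allylic alcohol with retention, the tertiary ring-fusion alcohol being too hindered to react.

**Compound list**

1 | hex-5-yn-2-one | CC(=O)CCC#C | starting material
2 | 2-methylhex-1-en-5-yne | C=C(C)CCC#C | intermediate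
3 | acrolein (prop-2-enal) | C=CC=O | starting material
4 | (3R)-8-methylnona-1,8-dien-4-yn-3-ol | C=C[C@@H](O)C#CCCC(C)=C | intermediate
5 | triethyl{[(3R)-8-methylnona-1,8-dien-4-yn-3-yl]oxy}silane | C=C[C@@H](O[Si](CC)(CC)CC)C#CCCC(C)=C | intermediate
6 | (E)-5-methylhex-3-en-2-one | CC(=O)/C=C/C(C)C | starting material
7 | (1R,4R)-1-methyl-3-(3-methylbut-3-en-1-yl)-4-(propan-2-yl)-2-[(1R)-1-(triethylsilyloxy)prop-2-en-1-yl]cyclopent-2-en-1-ol | C=C[C@@H](O[Si](CC)(CC)CC)C1=C(CCC(C)=C)[C@@H](C(C)C)C[C@@]1(C)O | intermediate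
8 | (1R,3R,8R)-1,6-dimethyl-3-(propan-2-yl)-8-(triethylsilyloxy)-1,2,3,4,5,8-hexahydroazulen-1-ol | CC[Si](CC)(CC)O[C@@H]1C=C(C)CCC2=C1[C@](C)(O)C[C@@H]2C(C)C | intermediate
9 | (1R,3R,3aS,8R,8aR)-3a,8a-epoxy-1,6-dimethyl-3-(propan-2-yl)-8-(triethylsilyloxy)-1,2,3,3a,4,5,8,8a-octahydroazulen-1-ol | CC[Si](CC)(CC)O[C@@H]1C=C(C)CC[C@@]2(O3)[C@]13[C@](C)(O)C[C@@H]2C(C)C | intermediate
10 | (3R,3aS,8R,8aS)-3a-hydroxy-6,8a-dimethyl-3-(propan-2-yl)-8-(triethylsilyloxy)-3,3a,4,5,8,8a-hexahydroazulen-1(2H)-one | CC[Si](CC)(CC)O[C@@H]1C=C(C)CC[C@]2(O)[C@@H](C(C)C)CC(=O)[C@@]12C | intermediate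
11 | (3R,3aS,8R,8aS)-3a,8-dihydroxy-6,8a-dimethyl-3-(propan-2-yl)-3,3a,4,5,8,8a-hexahydroazulen-1(2H)-one | O[C@@H]1C=C(C)CC[C@]2(O)[C@@H](C(C)C)CC(=O)[C@@]12C | intermediate
12 | anisole | COc1ccccc1 | starting material
13 | 4-methoxybenzoyl chloride | COc1ccc(C(=O)Cl)cc1 | intermediate
14 | (3R,3aS,8R,8aS)-3a-hydroxy-6,8a-dimethyl-1-oxo-3-(propan-2-yl)-1,2,3,3a,4,5,8,8a-octahydroazulen-8-yl 4-methoxybenzoate | COc1ccc(C(=O)O[C@@H]2C=C(C)CC[C@]3(O)[C@@H](C(C)C)CC(=O)[C@@]23C)cc1 | target

**Step count and risks**

Total step count: 9. Longest linear sequence: 8 (steps 1–7 and 9); step 8 is a one-step side branch.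

Three steps most likely to fail:

- **Step 4 (the new annulation).** The risks are open-chain reductive coupling instead of ketone capture, the wrong alkyne regiochemistry, or the wrong C1 epimer. The fallback uses known chemistry, sets out from 5 and comes back at 7. (E)-4-Methylpent-2-enoic acid and phenol (DCC, DMAP) give phenyl (E)-4-methylpent-2-enoate F1. The established zerovalent-nickel/chiral NHC/Et3B annulation of aryl enoates with internal alkynes then joins 5 and F1 to (4R)-3-(3-methylbut-3-en-1-yl)-4-(propan-2-yl)-2-[(1R)-1-(triethylsilyloxy)prop-2-en-1-yl]cyclopent-2-en-1-one F2, phenoxide being expelled after the alkenylnickel attacks the ester. MeLi/CeCl3 (THF, −78 °C) adds to the carbonyl anti to the isopropyl group and gives 7.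

- **Step 7 (the 1,2-methyl shift on the fused epoxide).** The risks are epoxide opening at C3a, or reluctance of the ring-fusion carbon to invert inside the bicycle. The fallback sets out from 7 and comes back at 10, with epoxidation and shift done before ring closure. VO(acac)2/t-BuOOH on 7 gives (1R,2R,4R,5S)-2-methyl-5-(3-methylbut-3-en-1-yl)-4-(propan-2-yl)-1-[(1R)-1-(triethylsilyloxy)prop-2-en-1-yl]-6-oxabicyclo[3.1.0]hexan-2-ol F3. ZnBr2 rearranges it on the unconstrained ring to (2S,3S,4R)-3-hydroxy-2-methyl-3-(3-methylbut-3-en-1-yl)-4-(propan-2-yl)-2-[(1R)-1-(triethylsilyloxy)prop-2-en-1-yl]cyclopentan-1-one F4. Ring-closing metathesis of F4 with the second-generation Grubbs catalyst gives 10, which aqueous HF converts to 11.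

- **Step 2 (asymmetric alkynylation of acrolein).** The risks are acrolein polymerisation and low enantiomeric excess. The fallback sets out from 2 and comes back at 4, replacing asymmetric catalysis with resolution. n-BuLi then acrolein (THF, −78 °C) gives racemic 8-methylnona-1,8-dien-4-yn-3-ol F5. Lipase-catalysed acetylation (Amano lipase PS, vinyl acetate, hexane) acylates the (R)-enantiomer to (3R)-8-methylnona-1,8-dien-4-yn-3-yl acetate F6, which is separated from the (S)-alcohol. K2CO3/MeOH returns 4. Should the lipase show the opposite preference, the unreacted (R)-alcohol is used directly.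

**Further compounds**

F1 | step 4 | phenyl (E)-4-methylpent-2-enoate | CC(C)/C=C/C(=O)Oc1ccccc1
F2 | step 4 | (4R)-3-(3-methylbut-3-en-1-yl)-4-(propan-2-yl)-2-[(1R)-1-(triethylsilyloxy)prop-2-en-1-yl]cyclopent-2-en-1-one | C=C[C@@H](O[Si](CC)(CC)CC)C1=C(CCC(C)=C)[C@@H](C(C)C)CC1=O
F3 | step 7 | (1R,2R,4R,5S)-2-methyl-5-(3-methylbut-3-en-1-yl)-4-(propan-2-yl)-1-[(1R)-1-(triethylsilyloxy)prop-2-en-1-yl]-6-oxabicyclo[3.1.0]hexan-2-ol | C=C[C@@H](O[Si](CC)(CC)CC)[C@]12O[C@@]1(CCC(C)=C)[C@@H](C(C)C)C[C@@]2(C)O
F4 | step 7 | (2S,3S,4R)-3-hydroxy-2-methyl-3-(3-methylbut-3-en-1-yl)-4-(propan-2-yl)-2-[(1R)-1-(triethylsilyloxy)prop-2-en-1-yl]cyclopentan-1-one | C=C[C@@H](O[Si](CC)(CC)CC)[C@]1(C)C(=O)C[C@H](C(C)C)[C@@]1(O)CCC(C)=C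
F5 | step 2 | racemic 8-methylnona-1,8-dien-4-yn-3-ol | C=CC(O)C#CCCC(C)=C
F6 | step 2 | (3R)-8-methylnona-1,8-dien-4-yn-3-yl acetate | C=C[C@@H](OC(C)=O)C#CCCC(C)=C
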